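The earlier runs and the new flask are simulated with constants of no real substance; scatter was added.

What oak left over at its last reading, 29.7% of its E after 90.0 min, is where we start: the E that has gone, less what G took, is the stock from which D comes.

| flask | E | G | temperature | remark | time |
|---|---|---|---|---|---|
| cedar | 0.26 M | 0.0255 M | 66 °C | run made earlier |  |
| oak | 0.38 M | 0.0255 M | 91 °C | run made earlier |  |
| larch | 0.51 M | 0.013 M | 66 °C | run made earlier |  |
| north-east | 0.51 M | 0.0255 M | 85 °C |  | 2.0 h |
| south-west | 0.51 M | 0.0255 M | 70 °C |  | 2.0 h |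
| south-east | 0.51 M | 0.0255 M | 55 °C |  | 2.0 h |
| north | 0.51 M | 0.0255 M | 100 °C |  | 2.0 h |

- cedar (time / h: D / %, E / %): 0.333: 1.3, 97.0; 0.500: 0.8, 94.1; 0.833: 2.6, 91.8; 1.50: 3.7, 86.2; 2.50: 3.8, 79.8; 4.00: 4.8, 71.0
- oak (time / min: D / %, E / %): 6.00: 4.8, 87.8; 20.0: 6.3, 68.4; 30.0: 11.0, 59.2; 50.0: 15.3, 45.5; 80.0: 19.8, 33.1; 90.0: 21.5, 29.7
- larch (time / h: D / %, E / %): 0.833: 1.4, 95.0; 1.50: 0.6, 90.8; 2.50: 1.8, 83.9; 3.00: 5.8, 80.2; 4.00: 6.0, 78.4

(each reading ± 1 percentage point)

- a species is counted by the E in it: one L counts as two
- amounts and yields of D count L too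
- reactions considered so far: E + D <-> L; E <-> J; E <-> D; E + G -> Q; E <-> X
- in an amount of D, one L counts as one D

1. the best flask by amount of D, in percent of the E charged; "all alike" if 1.5 percentage points covers them all (north-east / south-west / south-east / north / all alike)
2. amount of D at the end, in percent of the E charged, north-east
3. amount of D at the end, in percent of the E charged, south-west
4. amount of D at the end, in percent of the E charged, south-east
5. amount of D at the end, in percent of the E charged, north

We write the amount of D, as a part of the E charged, as a product of factors: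

D = s · (1 − g) · (1 − exp(−kt))

Here g is [G] over [E] in the charge, the toll of E + G → Q with G as limiting reagent; k is a first-order constant for the loss of E; s is still to be read. Which of these must be known well? In north g is 5.00%. Larch and oak, each with its own toll removed, give k:

larch 0.0544 h⁻¹, oak 0.763 h⁻¹

Carrying that ratio on per degree gives 1.97 h⁻¹ for north. Now we set each number at 0.5 of its value in turn. For north, g multiplies D by 1.03, k by 0.878, and s by 0.5, so s is the one to get right.

Oak's last reading gives s = 0.338, the selectivity: D per E lost beyond the toll. This reading carries the scatter of oak's D. It sits at a third, the zero of our scale, where 3 first-order exits from E run alike.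

north: 31.5% with E left 1.83%
north-east: 17.8%

So we put north first. The forecast also names north, with 31% there (24% to 38%) against our 31.5%, and 17%, 4% and 0.6% for north-east, south-west and south-east, and it calls its value for north “the least certain because it is extrapolated”.

The flasks give 33.9% in north, then 16.5%, 4.14% and 0.686% for north-east, south-west and south-east.

    E + D ⇌ L, settled at all times (K = 48.0 M⁻¹, ΔH = −35.0 kJ mol⁻¹)
    E ⇌ J (K = 0.140, k = 0.398 h⁻¹, Ea = 115 kJ mol⁻¹, ΔH = −44.0 kJ mol⁻¹)
    E ⇌ D (K = 1.74, k = 0.653 h⁻¹, Ea = 118 kJ mol⁻¹, ΔH = −15.0 kJ mol⁻¹)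
    E + G → Q (k = 31.7 M⁻¹ h⁻¹, Ea = 79.0 kJ mol⁻¹)
    E ⇌ X (K = 2.60, k = 0.559 h⁻¹, Ea = 105 kJ mol⁻¹, ΔH = −30.0 kJ mol⁻¹)
    (constants at 100 °C)

North still holds 11% unbound E at 2.00 h, more than our 1.83%. Put on the unbound E gone beyond the toll at that time, s gives 28.4%, while north's own amount of D over that same E reckons to 0.404.

For north read at 30 min, the same product gives 20.1%; the computed amount of D is 19.4%.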